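The ratio I want for this flask is that of two times: one grows with the charge of substrate, the other does not.

| flask | substrate | gas phase | remark | time |
|---|---|---|---|---|
| beta | 1.3 M | 140 mM (held) | run made earlier |  |
| eta | 3 M | 140 mM (held) | run made earlier |  |
| flask | 2.0 M | 140 mM (held) |  | 5.0 min |

- beta (time / min: target / %): 0.333: 3.2; 1.00: 8.7; 2.00: 12.4; 2.50: 17.7; 4.00: 23.6; 5.00: 25.8
- eta (time / min: target / %): 0.833: 3.6; 1.50: 10.0; 2.50: 12.8; 3.00: 14.5; 4.00: 18.2; 5.00: 20.6

(each reading ± 1 percentage point)

- how much target there is at 5.0 min, in percent of the substrate charged
- concentration of dissolved gas in solution at 5.0 min, in percent of saturation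

- what was read earlier has a scatter of 1 percentage point, one standard deviation
- at the start none of the gas phase is in solution

I replace each curve by its mean. The mean target time is the reading time divided by the yield, which is how long the whole charge would take to become target at the run's mean pace. It is 19.4 min for beta and 24.3 min for eta. A straight line through these two runs leaves a fixed time of 15.6 min, and the charge-bound time on that line equals the fixed time at a starting [substrate] I call the crossover charge, 5.43 M.

For the flask, the ratio of the charge-bound time to the fixed time is starting [substrate] over the crossover charge, 0.368. The two times sum to 21.4 min, so I expect 23.4% target.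

The error needs checking: beta made 17.7% by 2.50 min, then 8.1 percentage points more by 5.00 min. The mean is therefore the pace of no single moment, and I use it for the same reading time, with a scatter of 1 point. The readings do not show dissolved gas, so I give no figure for it.

The forecast gives 23% target and 80% of saturation, saying “saturation is higher, around 80%, and poorly determined”.

The flask gives 23.7% target and 93.5% of saturation.

    gas phase ⇌ dissolved gas, rate k1*(csat - [dissolved gas]) (kL = 0.110 s⁻¹)
    substrate + dissolved gas → target (k = 0.0150 M⁻¹ s⁻¹)
    substrate → side product A (k = 0.00260 s⁻¹)
    substrate + target → side product B (k = 0.00120 M⁻¹ s⁻¹)

At 5.00 min, the flask uses substrate for side product A 1.3 times as fast as for target, a selectivity factor. It holds 42.9% side product A, more than its 23.7% target.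

For a neighbour flask, the same but with starting [substrate] at 0.80 M, the ratio to the crossover charge is 0.147, so my reckoning gives 27.9% target. The computed result is 28.5%.

The readings are calculated with made-up constants.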